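Atom numbers are eudesmane numbers: ring A = C1–C5 and C10, ring B = C5–C10, C14 is the methyl on C10, C15 the carbon on C4, C11–C13 the unit on C7. Compound numbers are those of the steps and of the list after them. TBS = tert-butyldimethylsilyl, TES = triethylsilyl, Bn = benzyl.

## Analysis of the target

Target 37 is a trans-fused eudesmane (decalin with 5α-H and an axial 10β-methyl). It has seven stereocentres: C1, C4, C5, C6, C7, C8 and C10. Apart from the angular methyl, every substituent is equatorial: 1β-OH, 4α-CHO, 6α-OH, the 7β-acrylic acid unit and the 8α-acyloxy group. The array is therefore the thermodynamically preferred one.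

The sensitive groups are two α-methylene carbonyl Michael acceptors (the C11=C13 acrylic acid and the 2-(hydroxymethyl)acrylate), a free C12 acid γ to the free 6-OH (lactonisation to a 12,6-olide), an aldehyde on the epimerisable C4 that lies peri to O6 (lactol formation), and a base-labile ester on O8.

Three things make the synthesis hard. O6 and O8 are both secondary and equatorial, flank C7, and must end up different (free and acylated). The β face of ring B is screened by the axial C10 methyl, which is 1,3-diaxial to the β positions of C6 and C8, so hydride reagents attack from the α face and would give the axial alcohols, not the equatorial ones required. The closing steps must spare two acrylates, which rules out hydrogenolysis and strong base late in the route.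

The strategy rests on one feature: C6 and C8 carry oxygen on either side of C7, and the methyl-bearing quaternary C10 is β to both. Ring B is thus a masked 5,5-disubstituted cyclohexane-1,3-dione, the retron of a malonate annulated onto a ring-A 1-acetyl-2-methylcyclohexene.

## Retrosynthetic reasoning

**37 ⇐ 36.** The three hydroxyls (O1, O6, acrylate CH2OH) are uncovered last from silyl ethers, so that the hydroxy acid, the hydroxy aldehyde and the acrylates never meet base or hydrogen. The forward step must cleave two hindered secondary silyl ethers without lactonising the γ-hydroxy acid.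

**36 ⇐ 35 ⇐ 34.** The C15 aldehyde is made from the primary alcohol only after C12 has reached the acid level, because the chlorite oxidation that makes the acid would also oxidise a C15 aldehyde. C15 therefore carries the one silyl group (TES) that can be removed selectively.

**34 ⇐ 33 ⇐ 31 ⇐ 29.** The acrylic acid on C7 is cut at C11=C13 and at the oxidation level of C12: acid from enal 33, enal from aldehyde 31 by α-methylenation, aldehyde from the allyl group of 29 by ozonolysis. No ester or lactone of C12 ever has to be opened or deprotected next to the 6-OH, and no strong base is needed after the acrylate ester is in place.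

**29 ⇐ 24 + 27.** The O8–acyl bond is cut. Alcohol 24 has only the 8α-OH free, so no selection between O6 and O8 is needed at the acylation. Acid 27 comes from 25 in two steps.

**24 ⇐ 23 ⇐ 22.** The C8 carbinol is taken back to the ketone. The forward reduction must put hydrogen on the hindered β face, so it is a dissolving-metal (thermodynamic) reduction. The same step removes the benzyl group from O15, which is then re-covered as the TES ether.

**22 ⇐ 21 ⇐ 20 ⇐ 19.** The C6 oxygen is delivered as oxygen from the open α face: nucleophilic epoxidation of enone 19, then reductive opening of the α-C–O bond to aldol 21. Silylating 21 before the C8 alcohol exists is what differentiates O6 from O8.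

**19 ⇐ 17 ⇐ 16.** Enone 19 comes from the 2-substituted 1,3-dione 16 by enol ether formation, carbonyl reduction and hydrolysis with transposition. A direct hydride reduction of the enolised β-diketone is avoided, since it would give elimination products and the wrong (axial) carbinols.

**16 ⇐ 15.** The C7–C11 bond is cut. C7 of dione 15 is the only carbon between two carbonyls, so allylation there is regiochemically unambiguous. The allyl group is a masked CH2–CHO that survives the reductive steps.

**15 ⇐ 10 + 11 (key disconnection).** The C9–C10 and C7–C8 bonds are cut. Malonate 11 supplies C8 and C9; the acetyl group of 10 supplies C6 and C7. The forward step must create the quaternary C10 on the face anti to O1 and leave C5 in the trans fusion.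

**10 ⇐ 9 ⇐ 8 ⇐ 6.** The acetyl group is carried as an ethynyl group, so that the ring ketone of 6 is the only carbonyl present when C1 is set by catalyst-controlled (CBS) reduction. Hydration of the alkyne then gives the methyl ketone.

**6 ⇐ 4 ⇐ 2 + 3 ⇐ 1.** Enynone 6 arises from vinylogous ester 2 by α′-alkylation with 3 (C4–C15 bond), acetylide addition and acid transposition. The alkylation gives racemic C4, and an oxazaborolidine cannot correct a centre that already exists. The reduction is therefore used as a stereodivergent step on the racemate: both enantiomers of 6 receive the same C1 configuration, only the (4R) half emerges as the 1,4-trans alcohol 8, and the (4S) half is removed by chromatography at that point.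

## Alternatives that were turned down

**Alternative 1: oxidative radical bicyclisation of an acyclic malonate.**
- Disconnection: C4–C5 and C9–C10. Both rings are closed from the open-chain chloro-diene malonate A2.
- Forward step: Mn(OAc)3 (trivalent manganese), with Cu(OAc)2 (divalent copper) as co-oxidant, generates the malonyl radical at C4. Two 6-endo additions follow, and the α-chloro radical at C8 is oxidised and hydrolysed to the ketone of A1.
- For: both rings, C5 and C10 are formed in one step through a chair–chair transition state; the C8 ketone and a protected O6 are already differentiated.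
- Against: C4 ends as a geminal diester, so one ester must be removed and the other reduced, with C4 set afterwards by protonation. The C1 and C6 silyloxy stereocentres of A2 need two separate acyclic asymmetric operations, and both sit allylic to the central alkene, where they must also control the folding. In A1 only one carbonyl flanks C7, so the C11 unit would have to be introduced through a ketone enolate with a C7/C9 regiochemistry problem and a β-silyloxy leaving group.
- Comparison: Alternative 1 is stronger in skeletal step economy. The chosen route offers in its place a C7 that is uniquely acidic between two carbonyls and a ring-A precursor reached in six steps from a commodity dione.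

**Alternative 2: transannular cyclisation of a germacranolide epoxide.**
- Disconnection: C5–C10 across a ten-membered ring.
- Forward step: Lewis-acid opening of the 1β,10α-epoxide of A4, attack of the C4=C5 alkene on C10 with inversion, and loss of a C15 proton, giving A3.
- For: A3 already holds the C11 methylene, O6, O8, the 1β-hydroxyl and all ring stereocentres, which is the closest approach to the natural pattern.
- Against: A4 is a ten-membered E-alkene/epoxide lactone with four stereocentres; as a total-synthesis intermediate it is harder to reach than the target. The C4 cation partitions between exocyclic and endocyclic alkenes and tertiary alcohols. The 4(15)-alkene must be hydroborated in the presence of an α-methylene lactone. The 12,6-lactone must later be opened to the free hydroxy acid, which is incompatible with an acrylate ester on O8 and would have to precede the acylation, bringing the O6/O8 problem back.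
- Comparison: Alternative 2 is stronger in how much of the target the key step delivers. The chosen route offers a route from simple commercial materials and never passes through a lactone that must be reopened.

**Alternative 3: intramolecular Diels–Alder reaction of a nitroalkene.**
- Disconnection: C1–C2 and C5–C10.
- Forward step: heating triene A6 adds the (E)-nitroalkene to the diene and closes both rings to nitro-octalin A5.
- For: both rings and C1, C5 and C10 arise in one step. The C6/C7/C8 triad arrives on the tether with O6 and O8 already carrying different silyl groups. On that point it is stronger than the chosen route, which spends several steps on this differentiation.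
- Against: the triad of A6 needs several steps of acyclic stereocontrol. A β,β-disubstituted nitroalkene is a reluctant dienophile, and the trans fusion depends on an endo/exo preference that such tethers control poorly. The C3=C4 alkene must be reduced with control of C4 next to an isopropenyl group. The nitro group must be exchanged for the 1β-hydroxyl next to a quaternary carbon.
- Comparison: the chosen route offers in its place stereocentres on ring B that are set by thermodynamic or α-face arguments on a rigid decalin, not by transition-state selectivity in a cycloaddition.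

Key step: step 7

Assumption: the target is taken in the open 6-hydroxy-15-aldehyde, free C12 acid form as drawn; reversible closure of O6 onto C15 (lactol) in solution is treated as the same compound.

## Steps

Step 1
Reactants: 1 2-methylcyclohexane-1,3-dione
Product: 2 3-isobutoxy-2-methylcyclohex-2-en-1-one
Conditions: i-BuOH, TsOH·H2O (cat.), toluene, reflux, Dean–Stark
Reagents that add atoms: 2-methylpropan-1-ol, CC(C)CO
Why: Acid-catalysed enol etherification of a symmetrical cyclic 1,3-dione with azeotropic removal of water; only one vinylogous ester is possible.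

Step 2
Reactants: 2 3-isobutoxy-2-methylcyclohex-2-en-1-one; 3 benzyl chloromethyl ether
Product: 4 rac-6-[(benzyloxy)methyl]-3-isobutoxy-2-methylcyclohex-2-en-1-one
Conditions: LiN(i-Pr)2, THF, −78 °C; then 3, −78 → −20 °C
Reagents that add atoms: none
Why: Kinetic α′-deprotonation of the vinylogous ester gives the cross-conjugated lithium enolate, which is alkylated by the reactive α-chloro ether (enolate alkylation); the new centre (future C4) is formed as a racemate and is sorted out in step 4.

Step 3
Reactants: 4 rac-6-[(benzyloxy)methyl]-3-isobutoxy-2-methylcyclohex-2-en-1-one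
Product: 6 rac-4-[(benzyloxy)methyl]-3-ethynyl-2-methylcyclohex-2-en-1-one, via tertiary propargylic alcohol 5 (not isolated)
Conditions: HC≡CMgBr, THF, 0 °C → rt; then 1 M HCl, 0 °C → rt
Reagents that add atoms: ethynylmagnesium bromide, C#C[Mg]Br; water, O
Why: 1,2-Addition of the small acetylide to the vinylogous ester carbonyl and acid hydrolysis of the enol ether with allylic transposition (Stork–Danheiser sequence) place the two-carbon acetyl precursor on the future C5 and the ketone on the future C1.

Step 4
Reactants: 6 rac-4-[(benzyloxy)methyl]-3-ethynyl-2-methylcyclohex-2-en-1-one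
Product: 8 (1R,4R)-4-[(benzyloxy)methyl]-3-ethynyl-2-methylcyclohex-2-en-1-ol, via catecholborate ester 7 (not isolated)
Conditions: (S)-2-methyl-CBS-oxazaborolidine (20 mol%), catecholborane, toluene, −78 °C; then MeOH–H2O; chromatography
Reagents that add atoms: none
Why: Corey–Bakshi–Shibata reduction of an α-substituted cyclohexenone, in which the substituted alkene arm acts as the large group, so the (S)-catalyst should give the (1R) carbinol from both enantiomers of 6 whatever the remote C4 centre is; the carbinol is first bound as the catecholborate ester 7, which is hydrolysed on work-up. The (4R) enantiomer gives the 1,4-trans alcohol 8, whereas the (4S) enantiomer ends as the 1,4-cis C4 epimer, which is removed by chromatography, so at most half of 6 is carried on. Catecholborane is chosen because it spares the terminal alkyne at low temperature.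

Step 5
Reactants: 8 (1R,4R)-4-[(benzyloxy)methyl]-3-ethynyl-2-methylcyclohex-2-en-1-ol
Product: 9 tert-butyl{[(1R,4R)-4-[(benzyloxy)methyl]-3-ethynyl-2-methylcyclohex-2-en-1-yl]oxy}dimethylsilane
Conditions: TBSOTf, 2,6-lutidine, CH2Cl2, −78 → 0 °C
Reagents that add atoms: tert-butyldimethylsilyl trifluoromethanesulfonate, CC(C)(C)[Si](C)(C)OS(=O)(=O)C(F)(F)F
Why: Silylation of a secondary allylic alcohol with a silyl triflate; the TBS ether tolerates the alkoxide, dissolving-metal and mild acid steps ahead and is removable at the end without base or hydrogen.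

Step 6
Reactants: 9 tert-butyl{[(1R,4R)-4-[(benzyloxy)methyl]-3-ethynyl-2-methylcyclohex-2-en-1-yl]oxy}dimethylsilane
Product: 10 1-[(3R,6R)-6-[(benzyloxy)methyl]-3-[(tert-butyldimethylsilyl)oxy]-2-methylcyclohex-1-en-1-yl]ethan-1-one
Conditions: Ph3PAuCl (2 mol%), AgOSO2CF3 (2 mol%), 1,4-dioxane–H2O, 60 °C
Reagents that add atoms: water, O
Why: Gold-catalysed Markovnikov hydration of a terminal alkyne gives the methyl ketone, as in the conversion of 1-ethynylcyclohexene into 1-acetylcyclohexene; the conditions are close to neutral, so the allylic silyl ether and the C1 and C4 centres are untouched.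

Step 7
Reactants: 10 1-[(3R,6R)-6-[(benzyloxy)methyl]-3-[(tert-butyldimethylsilyl)oxy]-2-methylcyclohex-1-en-1-yl]ethan-1-one; 11 dimethyl malonate
Product: 15 15-(benzyloxy)-1β-[(tert-butyldimethylsilyl)oxy]-11,12,13-trinor-4βH,5αH-eudesmane-6,8-dione, via Michael adduct 12 (not isolated), via bicyclic keto ester 13 (not isolated), via keto acid 14 (not isolated)
Conditions: 11 (1.5 equiv), NaOMe (1.2 equiv), MeOH, reflux; then aq. KOH, reflux; then HCl to pH 3, 60 °C
Reagents that add atoms: none
Why: Sodium dimethyl malonate adds reversibly to C10 of the enone (Michael addition, C9–C10) to give 12, whose enolate equilibrates to the C7 methyl-ketone enolate; this attacks one malonate ester in a Claisen condensation (C7–C8) that closes ring B in the 6-exo-trig mode to give 13, and deprotonation of the acidic β-dicarbonyl product drains the unfavourable Michael equilibrium. Saponification of the remaining C9 ester and acidification give the β-keto acid 14, which loses CO2 on warming. The closest known reaction is the malonate Michael–Claisen synthesis of 5,5-disubstituted cyclohexane-1,3-diones (dimedone type) from β,β-disubstituted enones; a tetrasubstituted acceptor is known to be slow, hence excess malonate, high concentration and a long reaction time. C10 is controlled by the adjacent C1 silyloxy group, which should lie pseudoaxial to avoid A(1,2) strain with the C10 methyl, so that axial attack on the opposite face places C9 trans to O1 and leaves the methyl β. C5 is protonated reversibly next to the C6 carbonyl and should settle in the trans fusion, in which the C1 and C4 substituents are both equatorial. The step needs this C10 facial selectivity and an intact C1 centre: keeping malonate in excess over methoxide holds the free alkoxide low and so limits γ-deprotonation at C1–H, and the C10 epimer could cyclise only to a decalindione with both ring-A substituents axial or with a cis fusion, so the reversible Michael stage should feed the all-equatorial series.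

Step 8
Reactants: 15 15-(benzyloxy)-1β-[(tert-butyldimethylsilyl)oxy]-11,12,13-trinor-4βH,5αH-eudesmane-6,8-dione
Product: 16 7-allyl-15-(benzyloxy)-1β-[(tert-butyldimethylsilyl)oxy]-11,12,13-trinor-4βH,5αH-eudesmane-6,8-dione
Conditions: allyl methyl carbonate (1.05 equiv), Pd(PPh3)4 (3 mol%), THF, rt
Reagents that add atoms: allyl methyl carbonate, C=CCOC(=O)OC
Why: Tsuji–Trost C-allylation of a cyclic 1,3-dione under neutral conditions; C7 is the only carbon between two carbonyls, any O-allyl isomer is re-ionised by zerovalent palladium and funnelled to the C-allyl product, and one equivalent of carbonate limits double allylation.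

Step 9
Reactants: 16 7-allyl-15-(benzyloxy)-1β-[(tert-butyldimethylsilyl)oxy]-11,12,13-trinor-4βH,5αH-eudesmane-6,8-dione
Product: 17 7-allyl-15-(benzyloxy)-1β-[(tert-butyldimethylsilyl)oxy]-8-methoxy-11,12,13-trinor-4βH,5αH-eudesm-7-en-6-one
Conditions: Me2SO4, K2CO3, acetone, rt
Reagents that add atoms: dimethyl sulfate, COS(=O)(=O)OC
Why: The potassium enolate of the 2-substituted 1,3-dione is O-alkylated by the hard sulfate electrophile; O8 is flanked only by the C9 methylene whereas O6 is screened by the ring fusion and the peri C4 substituent, so the 8-methoxy enone should predominate, and any 6-methoxy isomer can be hydrolysed back to 16.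

Step 10
Reactants: 17 7-allyl-15-(benzyloxy)-1β-[(tert-butyldimethylsilyl)oxy]-8-methoxy-11,12,13-trinor-4βH,5αH-eudesm-7-en-6-one
Product: 19 7-allyl-15-(benzyloxy)-1β-[(tert-butyldimethylsilyl)oxy]-11,12,13-trinor-4βH,5αH-eudesm-6-en-8-one, via allylic alcohol 18 (not isolated)
Conditions: i-Bu2AlH, CH2Cl2, −78 °C; then 1 M HCl, THF, 0 °C
Reagents that add atoms: water, O
Why: 1,2-Reduction of the vinylogous ester carbonyl and acid hydrolysis of the γ-hydroxy enol ether with allylic transposition (Stork–Danheiser sequence) give the α-allyl enone. The C6 oxygen is given up on purpose, because hydride from the open α face would have set it axial; it is returned as oxygen from that same face in step 11.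

Step 11
Reactants: 19 7-allyl-15-(benzyloxy)-1β-[(tert-butyldimethylsilyl)oxy]-11,12,13-trinor-4βH,5αH-eudesm-6-en-8-one
Product: 20 7β-allyl-15-(benzyloxy)-1β-[(tert-butyldimethylsilyl)oxy]-6α,7α-epoxy-11,12,13-trinor-4βH,5αH-eudesman-8-one
Conditions: 30% H2O2, NaOH, MeOH, 0 °C → rt
Reagents that add atoms: hydrogen peroxide, OO
Why: Weitz–Scheffer nucleophilic epoxidation of an α-substituted cyclohexenone; the β face of C6 is 1,3-syn to the axial C10 methyl, so hydroperoxide should add from the α face and fix C6 with oxygen α, while the isolated allyl alkene is inert.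

Step 12
Reactants: 20 7β-allyl-15-(benzyloxy)-1β-[(tert-butyldimethylsilyl)oxy]-6α,7α-epoxy-11,12,13-trinor-4βH,5αH-eudesman-8-one
Product: 21 7β-allyl-15-(benzyloxy)-1β-[(tert-butyldimethylsilyl)oxy]-6α-hydroxy-11,12,13-trinor-4βH,5αH,7αH-eudesman-8-one
Conditions: SmI2 (2.5 equiv), THF–MeOH, −90 °C
Reagents that add atoms: none
Why: SmI2 reduces the ketone to a ketyl that expels the α C7–O bond (reductive opening of an α,β-epoxy ketone to the aldol), leaving C6 untouched; protonation of the samarium enolate along the axial α direction at C7 should give the equatorial allyl group, which is also the stable epimer next to the ketone.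

Step 13
Reactants: 21 7β-allyl-15-(benzyloxy)-1β-[(tert-butyldimethylsilyl)oxy]-6α-hydroxy-11,12,13-trinor-4βH,5αH,7αH-eudesman-8-one
Product: 22 7β-allyl-15-(benzyloxy)-1β,6α-bis[(tert-butyldimethylsilyl)oxy]-11,12,13-trinor-4βH,5αH,7αH-eudesman-8-one
Conditions: TBSOTf, 2,6-lutidine, CH2Cl2, −78 → 0 °C
Reagents that add atoms: tert-butyldimethylsilyl trifluoromethanesulfonate, CC(C)(C)[Si](C)(C)OS(=O)(=O)C(F)(F)F
Why: Silyl triflate silylation of a hindered secondary alcohol at low temperature, which also keeps the aldol from dehydrating; covering O6 before O8 exists as an alcohol is what differentiates the two oxygens.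

Step 14
Reactants: 22 7β-allyl-15-(benzyloxy)-1β,6α-bis[(tert-butyldimethylsilyl)oxy]-11,12,13-trinor-4βH,5αH,7αH-eudesman-8-one
Product: 23 7β-allyl-1β,6α-bis[(tert-butyldimethylsilyl)oxy]-11,12,13-trinor-4βH,5αH,7αH-eudesmane-8α,15-diol
Conditions: Li, NH3(l), THF, t-BuOH, −78 °C; then NH4Cl
Reagents that add atoms: none
Why: Dissolving-metal reduction runs through the ketyl and carbanion and gives the more stable equatorial 8α-alcohol, whereas the axial epimer expected from hydride attack on the open α face would be 1,3-diaxial to the C10 methyl. The same electrons cleave the benzyl ether (Birch-type debenzylation); the isolated alkene and the silyl ethers are inert.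

Step 15
Reactants: 23 7β-allyl-1β,6α-bis[(tert-butyldimethylsilyl)oxy]-11,12,13-trinor-4βH,5αH,7αH-eudesmane-8α,15-diol
Product: 24 7β-allyl-1β,6α-bis[(tert-butyldimethylsilyl)oxy]-15-[(triethylsilyl)oxy]-11,12,13-trinor-4βH,5αH,7αH-eudesman-8α-ol
Conditions: Et3SiCl (1.05 equiv), imidazole, CH2Cl2, −40 → 0 °C
Reagents that add atoms: chlorotriethylsilane, CC[Si](Cl)(CC)CC
Why: Selective silylation of the primary C15 hydroxyl over the secondary 8α-hydroxyl next to a branched carbon; TES is chosen because it can later be removed in the presence of the TBS ethers.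

Step 16
Reactants: 25 ethyl 2-(hydroxymethyl)acrylate
Product: 26 ethyl 2-{[(tert-butyldimethylsilyl)oxy]methyl}acrylate
Conditions: TBSCl, imidazole, DMF, rt
Reagents that add atoms: tert-butyldimethylsilyl chloride, CC(C)(C)[Si](C)(C)Cl
Why: Standard silylation of a primary allylic alcohol, so that the side-chain hydroxyl neither acylates itself nor is oxidised in step 23.

Step 17
Reactants: 26 ethyl 2-{[(tert-butyldimethylsilyl)oxy]methyl}acrylate
Product: 27 2-{[(tert-butyldimethylsilyl)oxy]methyl}acrylic acid
Conditions: LiOH, THF–H2O, 0 °C → rt; then 1 M HCl to pH 4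
Reagents that add atoms: lithium hydroxide, [Li+].[OH-]
Why: Saponification of the ethyl ester; the 1,1-disubstituted acrylate is a poor acceptor for hydroxide at low temperature and the primary silyl ether survives cold aqueous LiOH.

Step 18
Reactants: 24 7β-allyl-1β,6α-bis[(tert-butyldimethylsilyl)oxy]-15-[(triethylsilyl)oxy]-11,12,13-trinor-4βH,5αH,7αH-eudesman-8α-ol; 27 2-{[(tert-butyldimethylsilyl)oxy]methyl}acrylic acid
Product: 29 7β-allyl-1β,6α-bis[(tert-butyldimethylsilyl)oxy]-15-[(triethylsilyl)oxy]-11,12,13-trinor-4βH,5αH,7αH-eudesman-8α-yl 2-{[(tert-butyldimethylsilyl)oxy]methyl}acrylate, via mixed anhydride 28 (not isolated)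
Conditions: 27, 2,4,6-Cl3C6H2COCl, Et3N, THF, rt; then 24, DMAP, toluene, rt
Reagents that add atoms: none
Why: Yamaguchi esterification: mixed anhydride 28 acylates the only free hydroxyl, the equatorial 8α-OH; O6 is silylated and locked cis-diequatorial to O8 on the rigid decalin, so neither acyl nor silyl migration between them is geometrically possible.

Step 19
Reactants: 29 7β-allyl-1β,6α-bis[(tert-butyldimethylsilyl)oxy]-15-[(triethylsilyl)oxy]-11,12,13-trinor-4βH,5αH,7αH-eudesman-8α-yl 2-{[(tert-butyldimethylsilyl)oxy]methyl}acrylate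
Product: 31 1β,6α-bis[(tert-butyldimethylsilyl)oxy]-8α-(2-{[(tert-butyldimethylsilyl)oxy]methyl}acryloyloxy)-15-[(triethylsilyl)oxy]-13-nor-4βH,5αH,7αH-eudesman-12-al, via ozonide 30 (not isolated)
Conditions: O3, CH2Cl2, −78 °C (Sudan Red 7B end point); then PPh3, −78 °C → rt
Reagents that add atoms: ozone, [O-][O+]=O
Why: Ozonolysis with reductive work-up; ozone reacts much faster with the electron-rich monosubstituted alkene than with the ester-conjugated 1,1-disubstituted acrylate, and the indicator dye marks the end point before the acrylate is attacked.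

Step 20
Reactants: 31 1β,6α-bis[(tert-butyldimethylsilyl)oxy]-8α-(2-{[(tert-butyldimethylsilyl)oxy]methyl}acryloyloxy)-15-[(triethylsilyl)oxy]-13-nor-4βH,5αH,7αH-eudesman-12-al
Product: 33 1β,6α-bis[(tert-butyldimethylsilyl)oxy]-8α-(2-{[(tert-butyldimethylsilyl)oxy]methyl}acryloyloxy)-15-[(triethylsilyl)oxy]-4βH,5αH,7αH-eudesm-11(13)-en-12-al, via Mannich base 32 (not isolated)
Conditions: CH2=NMe2+ I− (Eschenmoser's salt), Et3N, CH2Cl2, rt
Reagents that add atoms: N,N-dimethylmethyleneiminium iodide, C=[N+](C)C.[I-]
Why: Mannich reaction of the enolisable aldehyde with the iminium salt, then amine-induced β-elimination of dimethylamine from 32 (α-methylenation of an aldehyde); no strong base is present, so the acrylate ester is untouched, and C7 is not α to the aldehyde and keeps its configuration.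

Step 21
Reactants: 33 1β,6α-bis[(tert-butyldimethylsilyl)oxy]-8α-(2-{[(tert-butyldimethylsilyl)oxy]methyl}acryloyloxy)-15-[(triethylsilyl)oxy]-4βH,5αH,7αH-eudesm-11(13)-en-12-al
Product: 34 1β,6α-bis[(tert-butyldimethylsilyl)oxy]-8α-(2-{[(tert-butyldimethylsilyl)oxy]methyl}acryloyloxy)-15-[(triethylsilyl)oxy]-4βH,5αH,7αH-eudesm-11(13)-en-12-oic acid
Conditions: NaClO2, NaH2PO4, 2-methyl-2-butene, t-BuOH–H2O, 0 °C → rt
Reagents that add atoms: sodium chlorite, [Na+].[O-]Cl=O
Why: Pinnick oxidation of an α,β-unsaturated aldehyde to the acrylic acid; the alkene scavenger removes hypochlorous acid, and the buffered medium leaves alkenes, ester and silyl ethers alone. C15 is still a silyl ether, so it cannot be over-oxidised.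

Step 22
Reactants: 34 1β,6α-bis[(tert-butyldimethylsilyl)oxy]-8α-(2-{[(tert-butyldimethylsilyl)oxy]methyl}acryloyloxy)-15-[(triethylsilyl)oxy]-4βH,5αH,7αH-eudesm-11(13)-en-12-oic acid
Product: 35 1β,6α-bis[(tert-butyldimethylsilyl)oxy]-8α-(2-{[(tert-butyldimethylsilyl)oxy]methyl}acryloyloxy)-15-hydroxy-4βH,5αH,7αH-eudesm-11(13)-en-12-oic acid
Conditions: PPTS (cat.), MeOH–CH2Cl2, 0 °C
Reagents that add atoms: none
Why: Mild acid-catalysed methanolysis cleaves a primary TES ether far faster than primary or hindered secondary TBS ethers; at 0 °C neither esterification of the acid nor lactonisation (O6 is still silylated) is expected.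

Step 23
Reactants: 35 1β,6α-bis[(tert-butyldimethylsilyl)oxy]-8α-(2-{[(tert-butyldimethylsilyl)oxy]methyl}acryloyloxy)-15-hydroxy-4βH,5αH,7αH-eudesm-11(13)-en-12-oic acid
Product: 36 1β,6α-bis[(tert-butyldimethylsilyl)oxy]-8α-(2-{[(tert-butyldimethylsilyl)oxy]methyl}acryloyloxy)-15-oxo-4βH,5αH,7αH-eudesm-11(13)-en-12-oic acid
Conditions: Dess–Martin periodinane, NaHCO3, CH2Cl2, 0 °C → rt
Reagents that add atoms: none
Why: Dess–Martin oxidation of the only free hydroxyl, a hindered primary alcohol, to the aldehyde under buffered non-basic conditions; C4 is not expected to epimerise, and the equatorial 4α-aldehyde is in any case the stable epimer, since the axial one would be 1,3-diaxial to the C10 methyl.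

Step 24
Reactants: 36 1β,6α-bis[(tert-butyldimethylsilyl)oxy]-8α-(2-{[(tert-butyldimethylsilyl)oxy]methyl}acryloyloxy)-15-oxo-4βH,5αH,7αH-eudesm-11(13)-en-12-oic acid
Product: 37 1β,6α-dihydroxy-8α-{[2-(hydroxymethyl)acryloyl]oxy}-15-oxo-4βH,5αH,7αH-eudesm-11(13)-en-12-oic acid
Conditions: HF·pyridine, pyridine, THF, 0 °C → rt
Reagents that add atoms: none
Why: Fluoride-mediated cleavage of the three TBS ethers with pyridine-buffered HF; no base is present, so the acrylate ester is neither cleaved nor attacked in a Michael sense, and the buffered acidity should be too low for fast lactonisation of the γ-hydroxy acid. The 8-O-acyl group cannot migrate to the cis-diequatorial O6.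

## Compound list

1 | 2-methylcyclohexane-1,3-dione | CC1C(=O)CCCC1=O | starting material
2 | 3-isobutoxy-2-methylcyclohex-2-en-1-one | CC(C)COC1=C(C)C(=O)CCC1 | intermediate
3 | benzyl chloromethyl ether | ClCOCc1ccccc1 | starting material
4 | rac-6-[(benzyloxy)methyl]-3-isobutoxy-2-methylcyclohex-2-en-1-one (racemic) | CC(C)COC1=C(C)C(=O)C(COCc2ccccc2)CC1 | intermediate
5 | rac-6-[(benzyloxy)methyl]-1-ethynyl-3-isobutoxy-2-methylcyclohex-2-en-1-ol (tertiary propargylic alcohol, diastereomer mixture) | CC(C)COC1=C(C)C(O)(C#C)C(COCc2ccccc2)CC1 | intermediate (not isolated)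
6 | rac-4-[(benzyloxy)methyl]-3-ethynyl-2-methylcyclohex-2-en-1-one (racemic) | C#CC1=C(C)C(=O)CCC1COCc2ccccc2 | intermediate
7 | 2-{[(1R,4R)-4-[(benzyloxy)methyl]-3-ethynyl-2-methylcyclohex-2-en-1-yl]oxy}-1,3,2-benzodioxaborole (catecholborate ester of 8) | C#CC1=C(C)[C@H](OB2Oc3ccccc3O2)CC[C@H]1COCc4ccccc4 | intermediate (not isolated)
8 | (1R,4R)-4-[(benzyloxy)methyl]-3-ethynyl-2-methylcyclohex-2-en-1-ol (1,4-trans) | C#CC1=C(C)[C@H](O)CC[C@H]1COCc2ccccc2 | intermediate
9 | tert-butyl{[(1R,4R)-4-[(benzyloxy)methyl]-3-ethynyl-2-methylcyclohex-2-en-1-yl]oxy}dimethylsilane | C#CC1=C(C)[C@H](O[Si](C)(C)C(C)(C)C)CC[C@H]1COCc2ccccc2 | intermediate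
10 | 1-[(3R,6R)-6-[(benzyloxy)methyl]-3-[(tert-butyldimethylsilyl)oxy]-2-methylcyclohex-1-en-1-yl]ethan-1-one (ring-A precursor: C1 β-OTBS, C4 α-CH2OBn) | CC(=O)C1=C(C)[C@H](O[Si](C)(C)C(C)(C)C)CC[C@H]1COCc2ccccc2 | intermediate
11 | dimethyl malonate | COC(=O)CC(=O)OC | starting material
12 | Michael adduct: dimethyl malonate bonded through C9 to C10 of ring A (10β-methyl, C9 on the α face, 5α-H with β-acetyl, 4α-CH2OBn, 1β-OTBS) | COC(=O)C(C(=O)OC)[C@]1(C)[C@@H](C(C)=O)[C@H](COCc2ccccc2)CC[C@H]1O[Si](C)(C)C(C)(C)C | intermediate (not isolated)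
13 | methyl 15-(benzyloxy)-1β-[(tert-butyldimethylsilyl)oxy]-6,8-dioxo-11,12,13-trinor-4βH,5αH-eudesmane-9-carboxylate (C9 epimers, enolised) | O=C1C(C(=O)OC)[C@]2(C)[C@@H](C(=O)C1)[C@H](COCc3ccccc3)CC[C@H]2O[Si](C)(C)C(C)(C)C | intermediate (not isolated)
14 | 15-(benzyloxy)-1β-[(tert-butyldimethylsilyl)oxy]-6,8-dioxo-11,12,13-trinor-4βH,5αH-eudesmane-9-carboxylic acid | O=C1C(C(=O)O)[C@]2(C)[C@@H](C(=O)C1)[C@H](COCc3ccccc3)CC[C@H]2O[Si](C)(C)C(C)(C)C | intermediate (not isolated)
15 | 15-(benzyloxy)-1β-[(tert-butyldimethylsilyl)oxy]-11,12,13-trinor-4βH,5αH-eudesmane-6,8-dione (trans-fused 10β-methyldecalin-6,8-dione) | O=C1C[C@]2(C)[C@@H](C(=O)C1)[C@H](COCc3ccccc3)CC[C@H]2O[Si](C)(C)C(C)(C)C | intermediate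
16 | 7-allyl-15-(benzyloxy)-1β-[(tert-butyldimethylsilyl)oxy]-11,12,13-trinor-4βH,5αH-eudesmane-6,8-dione (C7 enolised) | O=C1C[C@]2(C)[C@@H](C(=O)C1CC=C)[C@H](COCc3ccccc3)CC[C@H]2O[Si](C)(C)C(C)(C)C | intermediate
17 | 7-allyl-15-(benzyloxy)-1β-[(tert-butyldimethylsilyl)oxy]-8-methoxy-11,12,13-trinor-4βH,5αH-eudesm-7-en-6-one | COC=1C[C@]2(C)[C@@H](C(=O)C1CC=C)[C@H](COCc3ccccc3)CC[C@H]2O[Si](C)(C)C(C)(C)C | intermediate
18 | 7-allyl-15-(benzyloxy)-1β-[(tert-butyldimethylsilyl)oxy]-8-methoxy-11,12,13-trinor-4βH,5αH-eudesm-7-en-6-ol (C6 epimers) | COC=1C[C@]2(C)[C@@H](C(O)C1CC=C)[C@H](COCc3ccccc3)CC[C@H]2O[Si](C)(C)C(C)(C)C | intermediate (not isolated)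
19 | 7-allyl-15-(benzyloxy)-1β-[(tert-butyldimethylsilyl)oxy]-11,12,13-trinor-4βH,5αH-eudesm-6-en-8-one | O=C1C[C@]2(C)[C@@H](C=C1CC=C)[C@H](COCc3ccccc3)CC[C@H]2O[Si](C)(C)C(C)(C)C | intermediate
20 | 7β-allyl-15-(benzyloxy)-1β-[(tert-butyldimethylsilyl)oxy]-6α,7α-epoxy-11,12,13-trinor-4βH,5αH-eudesman-8-one | O=C1C[C@]2(C)[C@@H]([C@H]3O[C@]31CC=C)[C@H](COCc4ccccc4)CC[C@H]2O[Si](C)(C)C(C)(C)C | intermediate
21 | 7β-allyl-15-(benzyloxy)-1β-[(tert-butyldimethylsilyl)oxy]-6α-hydroxy-11,12,13-trinor-4βH,5αH,7αH-eudesman-8-one | O=C1C[C@]2(C)[C@@H]([C@@H](O)[C@@H]1CC=C)[C@H](COCc3ccccc3)CC[C@H]2O[Si](C)(C)C(C)(C)C | intermediate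
22 | 7β-allyl-15-(benzyloxy)-1β,6α-bis[(tert-butyldimethylsilyl)oxy]-11,12,13-trinor-4βH,5αH,7αH-eudesman-8-one | O=C1C[C@]2(C)[C@@H]([C@@H](O[Si](C)(C)C(C)(C)C)[C@@H]1CC=C)[C@H](COCc3ccccc3)CC[C@H]2O[Si](C)(C)C(C)(C)C | intermediate
23 | 7β-allyl-1β,6α-bis[(tert-butyldimethylsilyl)oxy]-11,12,13-trinor-4βH,5αH,7αH-eudesmane-8α,15-diol | O[C@H]1C[C@]2(C)[C@@H]([C@@H](O[Si](C)(C)C(C)(C)C)[C@@H]1CC=C)[C@H](CO)CC[C@H]2O[Si](C)(C)C(C)(C)C | intermediate
24 | 7β-allyl-1β,6α-bis[(tert-butyldimethylsilyl)oxy]-15-[(triethylsilyl)oxy]-11,12,13-trinor-4βH,5αH,7αH-eudesman-8α-ol | O[C@H]1C[C@]2(C)[C@@H]([C@@H](O[Si](C)(C)C(C)(C)C)[C@@H]1CC=C)[C@H](CO[Si](CC)(CC)CC)CC[C@H]2O[Si](C)(C)C(C)(C)C | intermediate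
25 | ethyl 2-(hydroxymethyl)acrylate | C=C(CO)C(=O)OCC | starting material
26 | ethyl 2-{[(tert-butyldimethylsilyl)oxy]methyl}acrylate | C=C(CO[Si](C)(C)C(C)(C)C)C(=O)OCC | intermediate
27 | 2-{[(tert-butyldimethylsilyl)oxy]methyl}acrylic acid | C=C(CO[Si](C)(C)C(C)(C)C)C(=O)O | intermediate
28 | 2-{[(tert-butyldimethylsilyl)oxy]methyl}acrylic 2,4,6-trichlorobenzoic anhydride | C=C(CO[Si](C)(C)C(C)(C)C)C(=O)OC(=O)c1c(Cl)cc(Cl)cc1Cl | intermediate (not isolated)
29 | 7β-allyl-1β,6α-bis[(tert-butyldimethylsilyl)oxy]-15-[(triethylsilyl)oxy]-11,12,13-trinor-4βH,5αH,7αH-eudesman-8α-yl 2-{[(tert-butyldimethylsilyl)oxy]methyl}acrylate | C=C(CO[Si](C)(C)C(C)(C)C)C(=O)O[C@H]1C[C@]2(C)[C@@H]([C@@H](O[Si](C)(C)C(C)(C)C)[C@@H]1CC=C)[C@H](CO[Si](CC)(CC)CC)CC[C@H]2O[Si](C)(C)C(C)(C)C | intermediate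
30 | ozonide of 29 (1,2,4-trioxolane at the former allyl alkene) | C=C(CO[Si](C)(C)C(C)(C)C)C(=O)O[C@H]1C[C@]2(C)[C@@H]([C@@H](O[Si](C)(C)C(C)(C)C)[C@@H]1CC3OCOO3)[C@H](CO[Si](CC)(CC)CC)CC[C@H]2O[Si](C)(C)C(C)(C)C | intermediate (not isolated)
31 | 1β,6α-bis[(tert-butyldimethylsilyl)oxy]-8α-(2-{[(tert-butyldimethylsilyl)oxy]methyl}acryloyloxy)-15-[(triethylsilyl)oxy]-13-nor-4βH,5αH,7αH-eudesman-12-al | C=C(CO[Si](C)(C)C(C)(C)C)C(=O)O[C@H]1C[C@]2(C)[C@@H]([C@@H](O[Si](C)(C)C(C)(C)C)[C@@H]1CC=O)[C@H](CO[Si](CC)(CC)CC)CC[C@H]2O[Si](C)(C)C(C)(C)C | intermediate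
32 | 11-[(dimethylamino)methyl] derivative of 31 (Mannich base, C11 epimers) | C=C(CO[Si](C)(C)C(C)(C)C)C(=O)O[C@H]1C[C@]2(C)[C@@H]([C@@H](O[Si](C)(C)C(C)(C)C)[C@@H]1C(CN(C)C)C=O)[C@H](CO[Si](CC)(CC)CC)CC[C@H]2O[Si](C)(C)C(C)(C)C | intermediate (not isolated)
33 | 1β,6α-bis[(tert-butyldimethylsilyl)oxy]-8α-(2-{[(tert-butyldimethylsilyl)oxy]methyl}acryloyloxy)-15-[(triethylsilyl)oxy]-4βH,5αH,7αH-eudesm-11(13)-en-12-al | C=C(CO[Si](C)(C)C(C)(C)C)C(=O)O[C@H]1C[C@]2(C)[C@@H]([C@@H](O[Si](C)(C)C(C)(C)C)[C@@H]1C(=C)C=O)[C@H](CO[Si](CC)(CC)CC)CC[C@H]2O[Si](C)(C)C(C)(C)C | intermediate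
34 | 1β,6α-bis[(tert-butyldimethylsilyl)oxy]-8α-(2-{[(tert-butyldimethylsilyl)oxy]methyl}acryloyloxy)-15-[(triethylsilyl)oxy]-4βH,5αH,7αH-eudesm-11(13)-en-12-oic acid | C=C(CO[Si](C)(C)C(C)(C)C)C(=O)O[C@H]1C[C@]2(C)[C@@H]([C@@H](O[Si](C)(C)C(C)(C)C)[C@@H]1C(=C)C(=O)O)[C@H](CO[Si](CC)(CC)CC)CC[C@H]2O[Si](C)(C)C(C)(C)C | intermediate
35 | 1β,6α-bis[(tert-butyldimethylsilyl)oxy]-8α-(2-{[(tert-butyldimethylsilyl)oxy]methyl}acryloyloxy)-15-hydroxy-4βH,5αH,7αH-eudesm-11(13)-en-12-oic acid | C=C(CO[Si](C)(C)C(C)(C)C)C(=O)O[C@H]1C[C@]2(C)[C@@H]([C@@H](O[Si](C)(C)C(C)(C)C)[C@@H]1C(=C)C(=O)O)[C@H](CO)CC[C@H]2O[Si](C)(C)C(C)(C)C | intermediate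
36 | 1β,6α-bis[(tert-butyldimethylsilyl)oxy]-8α-(2-{[(tert-butyldimethylsilyl)oxy]methyl}acryloyloxy)-15-oxo-4βH,5αH,7αH-eudesm-11(13)-en-12-oic acid | C=C(CO[Si](C)(C)C(C)(C)C)C(=O)O[C@H]1C[C@]2(C)[C@@H]([C@@H](O[Si](C)(C)C(C)(C)C)[C@@H]1C(=C)C(=O)O)[C@H](C=O)CC[C@H]2O[Si](C)(C)C(C)(C)C | intermediate
37 | 1β,6α-dihydroxy-8α-{[2-(hydroxymethyl)acryloyl]oxy}-15-oxo-4βH,5αH,7αH-eudesm-11(13)-en-12-oic acid (CNP0599450.1) | C=C(CO)C(=O)O[C@H]1C[C@]2(C)[C@@H]([C@@H](O)[C@@H]1C(=C)C(=O)O)[C@H](C=O)CC[C@H]2O | target

## Step count and least certain steps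

Total: 24 steps. Longest linear sequence: 22 steps (steps 1–15 and 18–24); steps 16–17 are a two-step side branch.

**Step 7 (key step).**
- What may go wrong: addition of the malonate anion to the tetrasubstituted, doubly flanked C10 may be too slow, so that retro-Michael reaction dominates. The nucleophile may enter on the face syn to O1, because the pseudoaxial C4 substituent hinders the anti face. γ-Deprotonation at C1–H may scramble or destroy the C1 centre. The long basic hydrolysis may cleave the C1 silyl ether.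
- Fallback (from 10, back at 15): the two bonds are made in two operations. A Lewis-acid-mediated Mukaiyama–Michael addition of 1-methoxy-1-(trimethylsilyloxy)ethene to 10 (TiCl4, CH2Cl2, −78 °C) forms C9–C10 without free alkoxide and gives, after work-up, the keto ester methyl [5β-acetyl-10β-methyl-1β-(TBSO)-4α-(benzyloxymethyl)cyclohexyl]acetate F1. An intramolecular Claisen condensation of F1 (KOt-Bu, THF, 0 °C → rt) then closes ring B to 15 directly, with no decarboxylation.

**Step 4.**
- What may go wrong: the remote C4 centre may erode catalyst control for one enantiomer of 6 (mismatched pair), the two diastereomeric carbinols may separate poorly, or the alkyne may be hydroborated. Half of the material is lost by design.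
- Fallback (from 6, back at 8): Luche reduction of 6 (NaBH4, CeCl3·7H2O, MeOH) and isolation of the racemic trans alcohol rac-(1R*,4R*)-4-[(benzyloxy)methyl]-3-ethynyl-2-methylcyclohex-2-en-1-ol F2. Lipase-mediated kinetic resolution of F2 (Burkholderia cepacia lipase, vinyl acetate) should acylate the (1R) enantiomer to the acetate (1R,4R)-4-[(benzyloxy)methyl]-3-ethynyl-2-methylcyclohex-2-en-1-yl acetate F3. Methanolysis of F3 (K2CO3, MeOH) gives 8.

**Step 11.**
- What may go wrong: hydroperoxide addition to the hindered β-carbon C6 may be sluggish, the face selectivity may be incomplete, or base may isomerise the enone through its C5 dienolate.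
- Fallback (from 19, back at 21, bypassing 20): copper-catalysed conjugate borylation of 19 (B2pin2, CuCl, NaOt-Bu, bis[2-(diphenylphosphino)phenyl] ether, MeOH, THF) from the α face gives the 6α-boronate 7β-allyl-15-(benzyloxy)-1β-(TBSO)-6α-(pinacolatoboryl)-11,12,13-trinor-4βH,5αH,7αH-eudesman-8-one F4. Oxidation of F4 with retention (NaBO3·4H2O, THF–H2O) gives 21.

**Step 14.**
- What may go wrong: competing enolisation of the ketone followed by β-elimination of the C6 silyloxy group, incomplete equilibration to the equatorial carbinol, or over-reduction.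
- Fallback (from 22, back at 23): kinetic hydride reduction followed by inversion. NaBH4 in MeOH gives the axial alcohol 7β-allyl-15-(benzyloxy)-1β,6α-bis(TBSO)-11,12,13-trinor-4βH,5αH,7αH-eudesman-8β-ol F5. Mitsunobu inversion of F5 (4-nitrobenzoic acid, PPh3, diisopropyl azodicarboxylate) gives the 8α-(4-nitrobenzoate) F6. Methanolysis of F6 (K2CO3, MeOH) gives 7β-allyl-15-(benzyloxy)-1β,6α-bis(TBSO)-11,12,13-trinor-4βH,5αH,7αH-eudesman-8α-ol F7. Reductive debenzylation of F7 with lithium 4,4′-di-tert-butylbiphenylide (THF, −78 °C) gives 23.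

**Step 24.**
- What may go wrong: the two hindered secondary silyl ethers may cleave slowly, and during the long exposure the freed 6-OH may lactonise onto the C12 acid, or the exocyclic C11=C13 alkene may drift into conjugation with C7.
- Fallback (from 34, back at 37): the acid is masked during desilylation and freed last under neutral conditions. Allylation of 34 (allyl bromide, KHCO3, DMF) gives the allyl ester of 34, F8. Removal of the TES group (PPTS, MeOH) gives the 15-hydroxy allyl ester F9. Dess–Martin oxidation gives the 15-oxo allyl ester F10. HF·pyridine gives the fully desilylated allyl ester of 37, F11. Deallylation of F11 (Pd(PPh3)4, PhSiH3, CH2Cl2) gives 37.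

## Further compounds

F1 | step 7 | methyl 2-[5β-acetyl-10β-methyl-1β-(tert-butyldimethylsilyloxy)-4α-(benzyloxymethyl)cyclohexyl]acetate (eudesmane numbering; C9 on the α face of C10, 5α-H) | COC(=O)C[C@]1(C)[C@@H](C(C)=O)[C@H](COCc2ccccc2)CC[C@H]1O[Si](C)(C)C(C)(C)C
F2 | step 4 | rac-(1R*,4R*)-4-[(benzyloxy)methyl]-3-ethynyl-2-methylcyclohex-2-en-1-ol (racemic trans alcohol, one enantiomer drawn) | C#CC1=C(C)[C@H](O)CC[C@H]1COCc2ccccc2
F3 | step 4 | (1R,4R)-4-[(benzyloxy)methyl]-3-ethynyl-2-methylcyclohex-2-en-1-yl acetate | C#CC1=C(C)[C@H](OC(C)=O)CC[C@H]1COCc2ccccc2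
F4 | step 11 | 7β-allyl-15-(benzyloxy)-1β-[(tert-butyldimethylsilyl)oxy]-6α-(4,4,5,5-tetramethyl-1,3,2-dioxaborolan-2-yl)-11,12,13-trinor-4βH,5αH,7αH-eudesman-8-one | O=C1C[C@]2(C)[C@@H]([C@@H](B3OC(C)(C)C(C)(C)O3)[C@@H]1CC=C)[C@H](COCc4ccccc4)CC[C@H]2O[Si](C)(C)C(C)(C)C
F5 | step 14 | 7β-allyl-15-(benzyloxy)-1β,6α-bis[(tert-butyldimethylsilyl)oxy]-11,12,13-trinor-4βH,5αH,7αH-eudesman-8β-ol | O[C@@H]1C[C@]2(C)[C@@H]([C@@H](O[Si](C)(C)C(C)(C)C)[C@@H]1CC=C)[C@H](COCc3ccccc3)CC[C@H]2O[Si](C)(C)C(C)(C)C
F6 | step 14 | 7β-allyl-15-(benzyloxy)-1β,6α-bis[(tert-butyldimethylsilyl)oxy]-11,12,13-trinor-4βH,5αH,7αH-eudesman-8α-yl 4-nitrobenzoate | O=C(O[C@H]1C[C@]2(C)[C@@H]([C@@H](O[Si](C)(C)C(C)(C)C)[C@@H]1CC=C)[C@H](COCc3ccccc3)CC[C@H]2O[Si](C)(C)C(C)(C)C)c4ccc(cc4)[N+](=O)[O-]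
F7 | step 14 | 7β-allyl-15-(benzyloxy)-1β,6α-bis[(tert-butyldimethylsilyl)oxy]-11,12,13-trinor-4βH,5αH,7αH-eudesman-8α-ol | O[C@H]1C[C@]2(C)[C@@H]([C@@H](O[Si](C)(C)C(C)(C)C)[C@@H]1CC=C)[C@H](COCc3ccccc3)CC[C@H]2O[Si](C)(C)C(C)(C)C
F8 | step 24 | allyl ester of 34 (allyl 1β,6α-bis(TBSO)-8α-acyloxy-15-(triethylsilyloxy)-eudesm-11(13)-en-12-oate) | C=C(CO[Si](C)(C)C(C)(C)C)C(=O)O[C@H]1C[C@]2(C)[C@@H]([C@@H](O[Si](C)(C)C(C)(C)C)[C@@H]1C(=C)C(=O)OCC=C)[C@H](CO[Si](CC)(CC)CC)CC[C@H]2O[Si](C)(C)C(C)(C)C
F9 | step 24 | 15-hydroxy allyl ester (allyl ester of 35) | C=C(CO[Si](C)(C)C(C)(C)C)C(=O)O[C@H]1C[C@]2(C)[C@@H]([C@@H](O[Si](C)(C)C(C)(C)C)[C@@H]1C(=C)C(=O)OCC=C)[C@H](CO)CC[C@H]2O[Si](C)(C)C(C)(C)C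
F10 | step 24 | 15-oxo allyl ester (allyl ester of 36) | C=C(CO[Si](C)(C)C(C)(C)C)C(=O)O[C@H]1C[C@]2(C)[C@@H]([C@@H](O[Si](C)(C)C(C)(C)C)[C@@H]1C(=C)C(=O)OCC=C)[C@H](C=O)CC[C@H]2O[Si](C)(C)C(C)(C)C
F11 | step 24 | allyl 1β,6α-dihydroxy-8α-{[2-(hydroxymethyl)acryloyl]oxy}-15-oxo-4βH,5αH,7αH-eudesm-11(13)-en-12-oate (allyl ester of 37) | C=C(CO)C(=O)O[C@H]1C[C@]2(C)[C@@H]([C@@H](O)[C@@H]1C(=C)C(=O)OCC=C)[C@H](C=O)CC[C@H]2O
A1 | alternative 1 | dimethyl 1β,6α-bis[(tert-butyldimethylsilyl)oxy]-8-oxo-11,12,13,15-tetranor-5α-eudesmane-4,4-dicarboxylate | O=C1C[C@]2(C)[C@@H]([C@@H](O[Si](C)(C)C(C)(C)C)C1)C(C(=O)OC)(C(=O)OC)CC[C@H]2O[Si](C)(C)C(C)(C)C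
A2 | alternative 1 | dimethyl 2-[(4E)-3,6-bis[(tert-butyldimethylsilyl)oxy]-8-chloro-4-methylnona-4,8-dien-1-yl]malonate (C1 and C6 configured as in the target) | COC(=O)C(C(=O)OC)CC[C@@H](O[Si](C)(C)C(C)(C)C)/C(C)=C/[C@@H](O[Si](C)(C)C(C)(C)C)CC(Cl)=C
A3 | alternative 2 | 8α-(triethylsilyloxy)-1β-hydroxyeudesma-4(15),11(13)-dien-12,6α-olide | CC[Si](CC)(CC)O[C@H]1C[C@]2(C)[C@@H]([C@@H](O3)[C@@H]1C(=C)C3=O)C(=C)CC[C@H]2O
A4 | alternative 2 | 8α-(triethylsilyloxy)-1β,10α-epoxygermacra-4E,11(13)-dien-12,6α-olide | CC[Si](CC)(CC)O[C@H]1C[C@@]2(C)O[C@@H]2CC/C(C)=C/[C@H]3OC(=O)C(=C)[C@H]13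
A5 | alternative 3 | trans-fused 1β-nitro-10β-methyl-octal-3-ene with 4-[(4-methoxybenzyloxy)methyl], 6α-OTBS, 7β-isopropenyl and 8α-OTES groups | CC[Si](CC)(CC)O[C@H]1C[C@]2(C)[C@@H]([C@@H](O[Si](C)(C)C(C)(C)C)[C@@H]1C(C)=C)C(COCc3ccc(OC)cc3)=CC[C@H]2[N+](=O)[O-]
A6 | alternative 3 | open-chain triene: (E)-nitroalkene C1=C10 tethered through C9–C8(OTES)–C7(isopropenyl)–C6(OTBS) to the C5=C4(CH2OPMB)–C3=C2 diene | [O-][N+](=O)/C=C(\C)C[C@H](O[Si](CC)(CC)CC)[C@@H](C(C)=C)[C@H](O[Si](C)(C)C(C)(C)C)/C=C(\COCc1ccc(OC)cc1)C=C
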